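The numbers in the tables are calculated with constants of no real substance; scatter was added.

We read the flask at 8.0 d, 48.0 h after the last reading of its own epsilon run.

| flask | substrate | coupling partner | temperature | remark | time |
|---|---|---|---|---|---|
| epsilon | 0.43 M | 1.5 equiv | 100 °C | the very flask that is asked about, followed so far |  |
| delta | 0.43 M | 1.5 equiv | 85 °C | run made earlier |  |
| flask | 0.43 M | 1.50 equiv | 100 °C |  | 8.0 d |

| run | time / h | product / % | substrate / % |
|---|---|---|---|
| epsilon | 30.0 | 53 | 0 |
| epsilon | 60.0 | 61 | 3 |
| epsilon | 96.0 | 67 | 0 |
| epsilon | 120 | 65 | 0 |
| epsilon | 144 | 67 | 0 |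
| delta | 60.0 | 35 | 0 |
| delta | 120 | 58 | 0 |
| delta | 192 | 63 | 0 |
| delta | 240 | 67 | 0 |
| delta | 288 | 67 | 0 |

(scatter of a reading: 2 percentage points)

- what is taken out of product is counted as made
- on the list of suspects stand: substrate -> intermediate A; intermediate A <-> intermediate B; intermediate A <-> intermediate C; coupling partner + intermediate B -> product; coupling partner + intermediate B <-> intermediate D
- additions bring no volume worth counting

- summer: change nothing and wait 15 d more
- dawn: at 8.0 d add coupling partner, 50.0% of the amount charged, then wait 15 d
- dusk: at 8.0 d take out 90% of the product then present, then wait 15 d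
- midnight: at 8.0 d raise the temperature by 25 K, then wait 15 d

- product, in percent of the substrate first charged, at 8.0 d
- what to do for the largest gain in product; "none" if nothing gains more than 2 percentage points (summer / dawn / dusk / midnight / none)
- product present, with what was taken out counted in, in percent of the substrate first charged, after dawn
- product present, with what was taken out counted in, in percent of the substrate first charged, after midnight

1. Start. In the epsilon run, substrate reads 0% at 30.0 h. Up to then, product has risen on average by a fraction 0.0177 /h of the charge.

2. Knee. From 30.0 h to 60.0 h the slope is 0.00267 /h, far less than before, so the curve bends before 60.0 h.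

3. Level. The last three readings average 66.3%, and the delta run also ends at 67%. This leaves a gap of 33.7% of the charge.

4. Reserve. Each product takes one coupling partner, so we reckon the partner reserve, one minus the product fraction over the equivalents charged, as 55.8% of its own charge. Closing the gap takes 22.4% of that charge, less than the reserve, so in this flask we take substrate as the limiting reagent and the level as no partner shortage. Dawn lifts the reserve to 106%, twice its present value.

5. Our reckoning. We put product at 8.0 d at 66.3%. With a scatter of 2 percentage points, the 48.0 h of level readings show no rise beyond that scatter.

The forecast gives 67%, a little above our level, with none as the best choice, 67% after dawn and 68% after midnight, holding “so release from the trap is negligible”.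

The flask gives 67.9%, and the best choice is midnight. The gains are 8.6 points for summer, 9.7 points for dawn, 8.6 points for dusk and 32 points for midnight, with 77.6% after dawn and 99.7% after midnight.

    substrate → intermediate A (k = 0.0100 /min, Ea = 115 kJ/mol)
    intermediate A ⇌ intermediate B (K = 0.810, k = 0.00180 /min, Ea = 118 kJ/mol, ΔH = −17.0 kJ/mol)
    intermediate A ⇌ intermediate C (K = 23.0, k = 5.80 × 10⁻⁴ /min, Ea = 112 kJ/mol, ΔH = −43.0 kJ/mol)
    coupling partner + intermediate B → product (k = 0.00550 /M/min, Ea = 87.0 kJ/mol)
    coupling partner + intermediate B ⇌ intermediate D (K = 0.170 /M, k = 0.00160 /M/min, Ea = 73.0 kJ/mol, ΔH = −16.0 kJ/mol)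
    (constants at 100 °C)

The reserve rule, which gave 55.8% from the readings, gives 54.7% of coupling partner for the flask's 67.9% of product at 192 h. At that time in the flask, the product step gives coupling partner a half-life of 84 d, longer than the 15 d of waiting, and intermediate C holds 31.3% against 0.244% of intermediate B. In the neighbour charged with 0.380 equiv, the same reckoning from its 33.5% of product gives a reserve of 11.8%, and that neighbour holds 12% of its coupling partner, with 61.7% in intermediate C.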